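Ring B of the target (C1–C4, C4a, C8a) carries oxygen at C1, C2 and C4 and hydrogen at C3. This is the substitution pattern of a 2-alkoxycyclobutenone whose C4 is bonded to the future C4a of ring A, so the synthesis rests on cutting C1–C8a. Heating the cyclobutenone opens it to a vinylketene. Its ketene carbon closes onto C8a, the only free ortho position because C5 bears the methyl group, so ring B and the C2 oxygen regiochemistry are settled in one operation. The precursor is the fully O-methylated benzophenone with a 4-methoxy-2-isopropoxycyclobutenone on ring A and an allyl group on ring C as pyrone handle.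

Key step: step 8

Remarks on the chemistry
- Numbering follows the target: C1(=O) next to C8a, C2–OH, C3–H, C4(=O) next to C4a, C5–CH3, C6–aroyl, C7–OH, C8–H. Ring A is the benzenoid ring, ring B the quinone, ring C the resorcinol ring and ring D the pyrone. The ring atoms C1–C4 of the cyclobutenone become C1–C4 of ring B.
- The target has no stereocentre. All chiral intermediates are racemic (or mixtures of diastereomers), and each of their stereocentres is erased later.
- The aryl group must sit on the four-ring carbon next to CH, not on the one next to C–OiPr.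
  - Addition of an aryllithium to 3-isopropoxycyclobutenedione gives the wrong isomer.
  - The adduct of a cyclobutenedione monoketal would need acid to unmask the ketal. Acid would instead ionise its tertiary, p-methoxybenzylic, enol-ether-conjugated carbinol and lead to a 3-arylcyclobutenedione.
  - The aryl group is therefore added to the symmetrical squarate, the alkoxide is capped as a methyl ether, and the carbonyl is moved by reduction and 1,3-transposition. The methyl ether is needed later anyway as the C4–OMe group.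
- Assumption: compounds 1, 3, 8 and 21 are purchased.

Step 1
Reactants: 1 2-methoxy-6-methylbenzaldehyde
Product: 2 3-bromo-6-methoxy-2-methylbenzaldehyde
Conditions: NBS, MeCN, 0 °C → rt, dark
Reagents that add atoms: N-bromosuccinimide, O=C1CCC(=O)N1Br
Why: Electrophilic aromatic bromination goes to the position para to methoxy, ortho to methyl and meta to formyl, where all three substituents agree, which puts bromine on the future C4a beside the future C5.

Step 2
Reactants: 3 1-allyl-3,5-dimethoxybenzene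
Product: 4 1-allyl-2-bromo-3,5-dimethoxybenzene
Conditions: NBS, MeCN, −10 → 0 °C, dark
Reagents that add atoms: N-bromosuccinimide, O=C1CCC(=O)N1Br
Why: Electrophilic aromatic bromination of a 5-alkylresorcinol dimethyl ether occurs para to one methoxy group and ortho to the other, beside the alkyl chain and not at the crowded carbon between the two methoxy groups, and in a polar solvent in the dark the activated ring reacts faster than the terminal alkene.

Step 3
Reactants: 4 1-allyl-2-bromo-3,5-dimethoxybenzene; 2 3-bromo-6-methoxy-2-methylbenzaldehyde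
Product: 6 (2-allyl-4,6-dimethoxyphenyl)(3-bromo-6-methoxy-2-methylphenyl)methanol (racemic), via aryllithium 5 (not isolated)
Conditions: 4, n-BuLi, THF, −78 °C; then 2, −78 → 0 °C; H2O
Reagents that add atoms: none
Why: Bromine–lithium exchange followed by 1,2-addition of the aryllithium to the aldehyde, which at −78 °C is much faster than aryl–aryl halogen exchange with the bromide of 2; the carbinol centre is racemic and is erased in step 4.

Step 4
Reactants: 6 (2-allyl-4,6-dimethoxyphenyl)(3-bromo-6-methoxy-2-methylphenyl)methanol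
Product: 7 (2-allyl-4,6-dimethoxyphenyl)(3-bromo-6-methoxy-2-methylphenyl)methanone
Conditions: Dess–Martin periodinane, CH2Cl2, 0 °C → rt
Reagents that add atoms: none
Why: Dess–Martin oxidation converts crowded secondary diaryl carbinols into tetra-ortho-substituted benzophenones under nearly neutral conditions and leaves the alkene and the aryl bromide untouched.

Step 5
Reactants: 7 (2-allyl-4,6-dimethoxyphenyl)(3-bromo-6-methoxy-2-methylphenyl)methanone; 8 diisopropyl squarate
Product: 11 4-[3-(2-allyl-4,6-dimethoxybenzoyl)-4-methoxy-2-methylphenyl]-2,3-diisopropoxy-4-methoxycyclobut-2-en-1-one (racemic), via aryllithium 9 (not isolated), via lithium alkoxide 10 (not isolated)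
Conditions: 7, n-BuLi, THF, −78 °C, short exchange time; cannulated into 8, THF, −78 °C; then MeOTf, −78 → 0 °C
Reagents that add atoms: methyl trifluoromethanesulfonate, COS(=O)(=O)C(F)(F)F
Why: Bromine–lithium exchange at −78 °C outruns attack on a diaryl ketone shielded by four ortho substituents, and 1,2-addition of an aryllithium to the symmetrical dialkyl squarate with capture of the tertiary alkoxide by MeOTf is the standard entry to 4-aryl-4-alkoxycyclobutenones; the quaternary centre forms as a racemate.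

Step 6
Reactants: 11 4-[3-(2-allyl-4,6-dimethoxybenzoyl)-4-methoxy-2-methylphenyl]-2,3-diisopropoxy-4-methoxycyclobut-2-en-1-one
Product: 12 4-[3-(2-allyl-4,6-dimethoxybenzoyl)-4-methoxy-2-methylphenyl]-2,3-diisopropoxy-4-methoxycyclobut-2-en-1-ol (racemic; both diastereomers)
Conditions: i-Bu2AlH (slight excess), CH2Cl2, −78 °C; aq KNaC4H4O6 (tartrate)
Reagents that add atoms: none
Why: 1,2-Reduction of the strained vinylogous-ester carbonyl (first half of a Stork–Danheiser transposition) should be much faster than hydride transfer to the tetra-ortho-substituted benzophenone; the carbinol centre forms without control, which does not matter because it becomes sp2 in step 7.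

Step 7
Reactants: 12 4-[3-(2-allyl-4,6-dimethoxybenzoyl)-4-methoxy-2-methylphenyl]-2,3-diisopropoxy-4-methoxycyclobut-2-en-1-ol
Product: 14 4-[3-(2-allyl-4,6-dimethoxybenzoyl)-4-methoxy-2-methylphenyl]-2-isopropoxy-4-methoxycyclobut-2-en-1-one (racemic), via allylic trifluoroacetate 13 (not isolated)
Conditions: (CF3CO)2O, 2,6-lutidine, CH2Cl2, −78 → 0 °C; then H2O
Reagents that add atoms: water, O
Why: Only the free secondary hydroxyl is acylated, the allylic trifluoroacetate ionises with the push of the vinylogous isopropoxy group, and water turns that oxocarbenium carbon into the new carbonyl with loss of propan-2-ol (Stork–Danheiser-type 1,3-carbonyl transposition as practised on squarate adducts), so the carbonyl ends beside the aryl-bearing carbon and the remaining isopropoxy group beside the carbonyl, while the buffered medium spares the tertiary methyl ether.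

Step 8
Reactants: 14 4-[3-(2-allyl-4,6-dimethoxybenzoyl)-4-methoxy-2-methylphenyl]-2-isopropoxy-4-methoxycyclobut-2-en-1-one
Product: 17 (2-allyl-4,6-dimethoxyphenyl)(5-hydroxy-6-isopropoxy-3,8-dimethoxy-1-methylnaphthalen-2-yl)methanone (target numbering: C1–OH; C2–OiPr; C4–OMe), via vinylketene 15 (not isolated), via ring-closed dienone 16 (not isolated)
Conditions: degassed p-xylene, reflux (138 °C), Ar, dilute
Reagents that add atoms: none
Why: Heating breaks the C1–C4 bond of the cyclobutenone in a conrotatory 4π electrocyclic opening in which the donor methoxy group on C4 turns outward, so vinylketene 15 forms with ring A cis to the ketene. The ketene carbon C1 then bonds to C8a in a disrotatory 6π electrocyclisation over C1=C2, C3=C4 and C4a=C8a, which closes the six-membered ring B as dienone 16, and a proton shift from C8a to the C1 oxygen restores aromaticity to give naphthol 17. The closest known reaction type is the Moore rearrangement of 4-aryl-4-hydroxy- and 4-aryl-4-alkoxycyclobutenones to hydroquinones and their monoethers. No stereocentre remains, because the quaternary centre of racemic 14 becomes sp2 on ring opening and the transient C8a centre of 16 is lost on tautomerisation. Two selectivities are needed: the site of closure is secured by the C5 methyl group, since closure at C5 would give a dienone that cannot aromatise and reverts, and the isopropoxy group is fixed at C2 by the constitution of 14, where the alkoxy carbon is bonded to the carbonyl carbon that becomes C1. The methyl ether on C4 also closes off the lactone pathway of a free hydroxyl and should give a monoprotected hydroquinone that is less sensitive to air.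

Step 9
Reactants: 17 (2-allyl-4,6-dimethoxyphenyl)(5-hydroxy-6-isopropoxy-3,8-dimethoxy-1-methylnaphthalen-2-yl)methanone
Product: 18 (2-allyl-4,6-dimethoxyphenyl)(6-isopropoxy-3,5,8-trimethoxy-1-methylnaphthalen-2-yl)methanone
Conditions: MeI, K2CO3, DMF, rt, Ar
Reagents that add atoms: iodomethane, CI
Why: Williamson ether synthesis on the only acidic hydroxyl group masks ring B as a 1,2,4-trialkoxynaphthalene that tolerates the enolate and oxidation chemistry to follow.

Step 10
Reactants: 18 (2-allyl-4,6-dimethoxyphenyl)(6-isopropoxy-3,5,8-trimethoxy-1-methylnaphthalen-2-yl)methanone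
Product: 20 2-[2-(6-isopropoxy-3,5,8-trimethoxy-1-methyl-2-naphthoyl)-3,5-dimethoxyphenyl]acetaldehyde, via vicinal diol 19 (not isolated)
Conditions: OsO4 (cat.), NaIO4, 2,6-lutidine, dioxane–H2O, rt
Reagents that add atoms: osmium tetroxide, O=[Os](=O)(=O)=O; sodium periodate, [Na+].[O-]I(=O)(=O)=O (terminal oxygen source)
Why: Lemieux–Johnson cleavage, in which OsO4 dihydroxylates the only isolated alkene and NaIO4 cleaves the diol, whereas aryl ethers and the hindered ketone are inert, unlike under ozonolysis, which would endanger the electron-rich naphthalene.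

Step 11
Reactants: 20 2-[2-(6-isopropoxy-3,5,8-trimethoxy-1-methyl-2-naphthoyl)-3,5-dimethoxyphenyl]acetaldehyde; 21 2,2,6-trimethyl-4H-1,3-dioxin-4-one
Product: 23 6-{3-[2-(6-isopropoxy-3,5,8-trimethoxy-1-methyl-2-naphthoyl)-3,5-dimethoxyphenyl]-2-hydroxypropyl}-2,2-dimethyl-4H-1,3-dioxin-4-one (racemic), via lithium dienolate 22 (not isolated)
Conditions: 21, LiN(i-Pr)2, THF, −78 °C; then 20, −78 °C; AcOH
Reagents that add atoms: none
Why: Vinylogous aldol addition, in which the lithium dienolate of the dioxinone attacks aldehydes through its exocyclic γ-carbon and the shielded diaryl ketone does not compete; the carbinol centre is racemic and is erased in step 12.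

Step 12
Reactants: 23 6-{3-[2-(6-isopropoxy-3,5,8-trimethoxy-1-methyl-2-naphthoyl)-3,5-dimethoxyphenyl]-2-hydroxypropyl}-2,2-dimethyl-4H-1,3-dioxin-4-one
Product: 24 6-{3-[2-(6-isopropoxy-3,5,8-trimethoxy-1-methyl-2-naphthoyl)-3,5-dimethoxyphenyl]-2-oxopropyl}-2,2-dimethyl-4H-1,3-dioxin-4-one
Conditions: Dess–Martin periodinane, CH2Cl2, 0 °C → rt
Reagents that add atoms: none
Why: Dess–Martin oxidation of the secondary alcohol is mild enough for the trialkoxynaphthalene, and the dioxinone keeps the β-keto acid unit masked during the oxidation.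

Step 13
Reactants: 24 6-{3-[2-(6-isopropoxy-3,5,8-trimethoxy-1-methyl-2-naphthoyl)-3,5-dimethoxyphenyl]-2-oxopropyl}-2,2-dimethyl-4H-1,3-dioxin-4-one
Product: 26 4-hydroxy-6-[2-(6-isopropoxy-3,5,8-trimethoxy-1-methyl-2-naphthoyl)-3,5-dimethoxybenzyl]-2H-pyran-2-one, via acylketene 25 (not isolated)
Conditions: toluene, reflux (110 °C), dilute
Reagents that add atoms: none
Why: Thermal retro-hetero-Diels–Alder loss of acetone gives an acylketene that is captured by the enol oxygen of the neighbouring ketone in a six-membered closure, the standard neutral synthesis of 6-substituted 4-hydroxy-2-pyrones, and the absence of base avoids aldol attack on the benzophenone carbonyl.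

Step 14
Reactants: 26 4-hydroxy-6-[2-(6-isopropoxy-3,5,8-trimethoxy-1-methyl-2-naphthoyl)-3,5-dimethoxybenzyl]-2H-pyran-2-one
Product: 28 6-{2,4-dihydroxy-6-[(4-hydroxy-2-oxo-2H-pyran-6-yl)methyl]benzoyl}-2,7-dihydroxy-5-methylnaphthalene-1,4-dione (CNP0141484.0), via naphthalenetriol 27 (not isolated)
Conditions: BBr3 (excess), CH2Cl2, −78 °C → rt; H2O; then EtOAc–H2O, stirred under air, rt
Reagents that add atoms: none
Why: BBr3 cleaves the five aryl methyl ethers and the isopropyl ether by Lewis-acid activation and bromide attack, and the liberated 1,2,4-trihydroxynaphthalene unit is autoxidised by air to the 2-hydroxy-1,4-naphthoquinone, as known for the parent triol, while the acylated resorcinol ring, the C7 phenol and the pyrone are not oxidised.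

Compound list
1 | 2-methoxy-6-methylbenzaldehyde | COc1cccc(C)c1C=O | starting material
2 | 3-bromo-6-methoxy-2-methylbenzaldehyde | COc1ccc(Br)c(C)c1C=O | intermediate
3 | 1-allyl-3,5-dimethoxybenzene | C=CCc1cc(OC)cc(OC)c1 | starting material
4 | 1-allyl-2-bromo-3,5-dimethoxybenzene | C=CCc1cc(OC)cc(OC)c1Br | intermediate
5 | (2-allyl-4,6-dimethoxyphenyl)lithium | [Li]c1c(CC=C)cc(OC)cc1OC | intermediate
6 | (2-allyl-4,6-dimethoxyphenyl)(3-bromo-6-methoxy-2-methylphenyl)methanol, racemic | OC(c1c(CC=C)cc(OC)cc1OC)c1c(C)c(Br)ccc1OC | intermediate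
7 | (2-allyl-4,6-dimethoxyphenyl)(3-bromo-6-methoxy-2-methylphenyl)methanone | O=C(c1c(CC=C)cc(OC)cc1OC)c1c(C)c(Br)ccc1OC | intermediate
8 | diisopropyl squarate (3,4-diisopropoxycyclobut-3-ene-1,2-dione) | CC(C)OC1=C(OC(C)C)C(=O)C1=O | starting material
9 | [3-(2-allyl-4,6-dimethoxybenzoyl)-4-methoxy-2-methylphenyl]lithium | [Li]c1ccc(OC)c(C(=O)c2c(CC=C)cc(OC)cc2OC)c1C | intermediate
10 | lithium 1-[3-(2-allyl-4,6-dimethoxybenzoyl)-4-methoxy-2-methylphenyl]-2,3-diisopropoxy-4-oxocyclobut-2-en-1-olate, racemic | [Li+].[O-]C1(c2ccc(OC)c(C(=O)c3c(CC=C)cc(OC)cc3OC)c2C)C(OC(C)C)=C(OC(C)C)C1=O | intermediate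
11 | 4-[3-(2-allyl-4,6-dimethoxybenzoyl)-4-methoxy-2-methylphenyl]-2,3-diisopropoxy-4-methoxycyclobut-2-en-1-one, racemic | COC1(c2ccc(OC)c(C(=O)c3c(CC=C)cc(OC)cc3OC)c2C)C(OC(C)C)=C(OC(C)C)C1=O | intermediate
12 | 4-[3-(2-allyl-4,6-dimethoxybenzoyl)-4-methoxy-2-methylphenyl]-2,3-diisopropoxy-4-methoxycyclobut-2-en-1-ol, racemic, both diastereomers | COC1(c2ccc(OC)c(C(=O)c3c(CC=C)cc(OC)cc3OC)c2C)C(OC(C)C)=C(OC(C)C)C1O | intermediate
13 | trifluoroacetate ester of 12 | COC1(c2ccc(OC)c(C(=O)c3c(CC=C)cc(OC)cc3OC)c2C)C(OC(C)C)=C(OC(C)C)C1OC(=O)C(F)(F)F | intermediate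
14 | 4-[3-(2-allyl-4,6-dimethoxybenzoyl)-4-methoxy-2-methylphenyl]-2-isopropoxy-4-methoxycyclobut-2-en-1-one, racemic (key-step precursor, tertiary oxygen as methyl ether) | COC1(c2ccc(OC)c(C(=O)c3c(CC=C)cc(OC)cc3OC)c2C)C=C(OC(C)C)C1=O | intermediate
15 | (3E)-4-[3-(2-allyl-4,6-dimethoxybenzoyl)-4-methoxy-2-methylphenyl]-2-isopropoxy-4-methoxybuta-1,3-dien-1-one (aryl cis to the ketene) | O=C=C(OC(C)C)/C=C(/OC)c1ccc(OC)c(C(=O)c2c(CC=C)cc(OC)cc2OC)c1C | intermediate
16 | 6-(2-allyl-4,6-dimethoxybenzoyl)-2-isopropoxy-4,7-dimethoxy-5-methylnaphthalen-1(8aH)-one, racemic | O=C1C(OC(C)C)=CC(OC)=C2C(C)=C(C(=O)c3c(CC=C)cc(OC)cc3OC)C(OC)=CC12 | intermediate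
17 | (2-allyl-4,6-dimethoxyphenyl)(5-hydroxy-6-isopropoxy-3,8-dimethoxy-1-methylnaphthalen-2-yl)methanone (key-step product) | Cc1c(C(=O)c3c(CC=C)cc(OC)cc3OC)c(OC)cc2c(O)c(OC(C)C)cc(OC)c12 | intermediate
18 | (2-allyl-4,6-dimethoxyphenyl)(6-isopropoxy-3,5,8-trimethoxy-1-methylnaphthalen-2-yl)methanone | Cc1c(C(=O)c3c(CC=C)cc(OC)cc3OC)c(OC)cc2c(OC)c(OC(C)C)cc(OC)c12 | intermediate
19 | [2-(2,3-dihydroxypropyl)-4,6-dimethoxyphenyl](6-isopropoxy-3,5,8-trimethoxy-1-methylnaphthalen-2-yl)methanone, racemic | Cc1c(C(=O)c3c(CC(O)CO)cc(OC)cc3OC)c(OC)cc2c(OC)c(OC(C)C)cc(OC)c12 | intermediate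
20 | 2-[2-(6-isopropoxy-3,5,8-trimethoxy-1-methyl-2-naphthoyl)-3,5-dimethoxyphenyl]acetaldehyde | Cc1c(C(=O)c3c(CC=O)cc(OC)cc3OC)c(OC)cc2c(OC)c(OC(C)C)cc(OC)c12 | intermediate
21 | 2,2,6-trimethyl-4H-1,3-dioxin-4-one | CC1=CC(=O)OC(C)(C)O1 | starting material
22 | lithium 2,2-dimethyl-6-methylidene-6H-1,3-dioxin-4-olate | [Li+].[O-]C1=CC(=C)OC(C)(C)O1 | intermediate
23 | 6-{3-[2-(6-isopropoxy-3,5,8-trimethoxy-1-methyl-2-naphthoyl)-3,5-dimethoxyphenyl]-2-hydroxypropyl}-2,2-dimethyl-4H-1,3-dioxin-4-one, racemic | Cc1c(C(=O)c3c(CC(O)CC4=CC(=O)OC(C)(C)O4)cc(OC)cc3OC)c(OC)cc2c(OC)c(OC(C)C)cc(OC)c12 | intermediate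
24 | 6-{3-[2-(6-isopropoxy-3,5,8-trimethoxy-1-methyl-2-naphthoyl)-3,5-dimethoxyphenyl]-2-oxopropyl}-2,2-dimethyl-4H-1,3-dioxin-4-one | Cc1c(C(=O)c3c(CC(=O)CC4=CC(=O)OC(C)(C)O4)cc(OC)cc3OC)c(OC)cc2c(OC)c(OC(C)C)cc(OC)c12 | intermediate
25 | 6-[2-(6-isopropoxy-3,5,8-trimethoxy-1-methyl-2-naphthoyl)-3,5-dimethoxyphenyl]hex-1-ene-1,3,5-trione | Cc1c(C(=O)c3c(CC(=O)CC(=O)C=C=O)cc(OC)cc3OC)c(OC)cc2c(OC)c(OC(C)C)cc(OC)c12 | intermediate
26 | 4-hydroxy-6-[2-(6-isopropoxy-3,5,8-trimethoxy-1-methyl-2-naphthoyl)-3,5-dimethoxybenzyl]-2H-pyran-2-one | Cc1c(C(=O)c3c(Cc4cc(O)cc(=O)o4)cc(OC)cc3OC)c(OC)cc2c(OC)c(OC(C)C)cc(OC)c12 | intermediate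
27 | 4-hydroxy-6-[3,5-dihydroxy-2-(3,5,6,8-tetrahydroxy-1-methyl-2-naphthoyl)benzyl]-2H-pyran-2-one | Cc1c(C(=O)c3c(Cc4cc(O)cc(=O)o4)cc(O)cc3O)c(O)cc2c(O)c(O)cc(O)c12 | intermediate
28 | 6-{2,4-dihydroxy-6-[(4-hydroxy-2-oxo-2H-pyran-6-yl)methyl]benzoyl}-2,7-dihydroxy-5-methylnaphthalene-1,4-dione | Cc1c(C(=O)c2c(O)cc(O)cc2Cc2cc(O)cc(=O)o2)c(O)cc2c1C(=O)C=C(O)C2=O | target

Total step count: 14.
Longest linear sequence: 13 steps (steps 1 and 3–14; step 2 is the side branch).

Steps most likely to fail

Step 8. The 6π closure may be slow, because C8a lies para to the aroyl group and ring A is twisted by the C5 methyl group and the bulky benzoyl unit. The vinylketene could then be lost by dimerisation, by capture of traces of water or by unproductive re-closure. The fallback builds ring B before the two aryl halves are joined, on a smaller ring A without the acyl group. It sets out from 2 and comes back at 18.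
- Aldehyde 2 would be treated with ethane-1,2-diol and TsOH in toluene with removal of water to give 2-(3-bromo-6-methoxy-2-methylphenyl)-1,3-dioxolane F1.
- Exchange with n-BuLi, addition to 8 and capture with MeOTf would give 4-[3-(1,3-dioxolan-2-yl)-4-methoxy-2-methylphenyl]-2,3-diisopropoxy-4-methoxycyclobut-2-en-1-one F2.
- Reduction with i-Bu2AlH would give 4-[3-(1,3-dioxolan-2-yl)-4-methoxy-2-methylphenyl]-2,3-diisopropoxy-4-methoxycyclobut-2-en-1-ol F3.
- Treatment with (CF3CO)2O and 2,6-lutidine and then water would give 4-[3-(1,3-dioxolan-2-yl)-4-methoxy-2-methylphenyl]-2-isopropoxy-4-methoxycyclobut-2-en-1-one F4.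
- Thermolysis in p-xylene would give 6-(1,3-dioxolan-2-yl)-2-isopropoxy-4,7-dimethoxy-5-methylnaphthalen-1-ol F5.
- MeI and K2CO3 would give 2-(6-isopropoxy-3,5,8-trimethoxy-1-methylnaphthalen-2-yl)-1,3-dioxolane F6.
- Dilute aqueous acid in THF would release 6-isopropoxy-3,5,8-trimethoxy-1-methyl-2-naphthaldehyde F7.
- Addition of aryllithium 5 would give (2-allyl-4,6-dimethoxyphenyl)(6-isopropoxy-3,5,8-trimethoxy-1-methylnaphthalen-2-yl)methanol F8, and Dess–Martin oxidation of that carbinol returns to 18.

Step 5. Several processes could lower the conversion: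
- n-BuLi or the aryllithium may attack the benzophenone, by carbonyl addition or by displacement of an ortho methoxy group.
- Proton transfer from the allylic–benzylic CH2 may quench the aryllithium.
- O-methylation of the crowded alkoxide may be incomplete.

The fallback keeps the bridging carbon at the carbinol level during the organolithium step. It sets out from 6 and comes back at 11.
- Carbinol 6 would be treated with two equivalents of n-BuLi (deprotonation, then exchange) and added to 8. After a neutral work-up this gives 4-{3-[(2-allyl-4,6-dimethoxyphenyl)(hydroxy)methyl]-4-methoxy-2-methylphenyl}-4-hydroxy-2,3-diisopropoxycyclobut-2-en-1-one F9.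
- Dess–Martin periodinane or MnO2 would oxidise only the secondary carbinol to 4-[3-(2-allyl-4,6-dimethoxybenzoyl)-4-methoxy-2-methylphenyl]-4-hydroxy-2,3-diisopropoxycyclobut-2-en-1-one F10.
- MeI with Ag2O would methylate the tertiary hydroxyl to give 11.

Step 14. The sixfold dealkylation may stop at the non-chelated ether para to the ketone. The Lewis acid may also induce cyclisation between the ketone and neighbouring nucleophilic positions, or the polyphenol may be over-oxidised during the aerobic work-up. The fallback separates oxidation from dealkylation. It sets out from 26 and comes back at 28.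
- Two equivalents of (NH4)2Ce(NO3)6 in MeCN–H2O at 0 °C would remove the C1 and C4 methyl groups oxidatively from the trialkoxynaphthalene, by far the most easily oxidised part. This gives 6-{2,4-dimethoxy-6-[(4-hydroxy-2-oxo-2H-pyran-6-yl)methyl]benzoyl}-2-isopropoxy-7-methoxy-5-methylnaphthalene-1,4-dione F11.
- BBr3 then has to cleave only three aryl methyl ethers and the labile vinylogous isopropyl ester, and no air oxidation is needed to reach 28.

Further compounds
F1 | step 8 | 2-(3-bromo-6-methoxy-2-methylphenyl)-1,3-dioxolane | COc1ccc(Br)c(C)c1C1OCCO1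
F2 | step 8 | 4-[3-(1,3-dioxolan-2-yl)-4-methoxy-2-methylphenyl]-2,3-diisopropoxy-4-methoxycyclobut-2-en-1-one, racemic | COC1(c2ccc(OC)c(C3OCCO3)c2C)C(OC(C)C)=C(OC(C)C)C1=O
F3 | step 8 | 4-[3-(1,3-dioxolan-2-yl)-4-methoxy-2-methylphenyl]-2,3-diisopropoxy-4-methoxycyclobut-2-en-1-ol, racemic, both diastereomers | COC1(c2ccc(OC)c(C3OCCO3)c2C)C(OC(C)C)=C(OC(C)C)C1O
F4 | step 8 | 4-[3-(1,3-dioxolan-2-yl)-4-methoxy-2-methylphenyl]-2-isopropoxy-4-methoxycyclobut-2-en-1-one, racemic | COC1(c2ccc(OC)c(C3OCCO3)c2C)C=C(OC(C)C)C1=O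
F5 | step 8 | 6-(1,3-dioxolan-2-yl)-2-isopropoxy-4,7-dimethoxy-5-methylnaphthalen-1-ol | Cc1c(C3OCCO3)c(OC)cc2c(O)c(OC(C)C)cc(OC)c12
F6 | step 8 | 2-(6-isopropoxy-3,5,8-trimethoxy-1-methylnaphthalen-2-yl)-1,3-dioxolane | Cc1c(C3OCCO3)c(OC)cc2c(OC)c(OC(C)C)cc(OC)c12
F7 | step 8 | 6-isopropoxy-3,5,8-trimethoxy-1-methyl-2-naphthaldehyde | Cc1c(C=O)c(OC)cc2c(OC)c(OC(C)C)cc(OC)c12
F8 | step 8 | (2-allyl-4,6-dimethoxyphenyl)(6-isopropoxy-3,5,8-trimethoxy-1-methylnaphthalen-2-yl)methanol, racemic | Cc1c(C(O)c3c(CC=C)cc(OC)cc3OC)c(OC)cc2c(OC)c(OC(C)C)cc(OC)c12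
F9 | step 5 | 4-{3-[(2-allyl-4,6-dimethoxyphenyl)(hydroxy)methyl]-4-methoxy-2-methylphenyl}-4-hydroxy-2,3-diisopropoxycyclobut-2-en-1-one, racemic, both diastereomers | OC1(c2ccc(OC)c(C(O)c3c(CC=C)cc(OC)cc3OC)c2C)C(OC(C)C)=C(OC(C)C)C1=O
F10 | step 5 | 4-[3-(2-allyl-4,6-dimethoxybenzoyl)-4-methoxy-2-methylphenyl]-4-hydroxy-2,3-diisopropoxycyclobut-2-en-1-one, racemic | OC1(c2ccc(OC)c(C(=O)c3c(CC=C)cc(OC)cc3OC)c2C)C(OC(C)C)=C(OC(C)C)C1=O
F11 | step 14 | 6-{2,4-dimethoxy-6-[(4-hydroxy-2-oxo-2H-pyran-6-yl)methyl]benzoyl}-2-isopropoxy-7-methoxy-5-methylnaphthalene-1,4-dione | Cc1c(C(=O)c3c(Cc4cc(O)cc(=O)o4)cc(OC)cc3OC)c(OC)cc2c1C(=O)C=C(OC(C)C)C2=O
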